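## Analysis of the target

The target (20) is a cis-fused decalin of the eremophilane type. Numbering used throughout: ring A is C1–C5 plus C10, with the ketone at C2, the secondary methyl C15 on C4 and the angular methyl C14 on the quaternary C5; ring B is C5–C10, with the isopropenyl group (C11–C13) on C7, the (2R)-2-methylbutanoate on O8 and the tiglate on O9. There are six ring stereocentres (4S,5R,7R,8R,9S,10S) and the (R) centre of the saturated ester. Both methyls, H10 and the isopropenyl group lie on the β-face; the two oxygens lie on the α-face. In the chair–chair conformer that keeps the isopropenyl group equatorial, C14 (on ring B) and O8 are equatorial, whereas O9 is axial and syn-axial to C4. Four contiguous stereocentres (C7–C10) abut the quaternary C5, which carries the C4 stereocentre on its other side. Sensitive points are two different esters on a cis-diol (1,2-acyl migration), a 1,1-disubstituted alkene that rules out late hydrogenation and most oxidants, C10 (epimerisable whenever C9 is a ketone) and the α-branched acyl groups. The hard problems are the cis ring fusion next to the vicinal C4/C5 methyl pair, placing the isopropenyl group at C7 cis to C14, and telling O8 from O9. The feature that invites the key step is on ring B: C7 (isopropenyl) and C8 (oxygen) form a trans-2-isopropenylcyclohexanol unit with a further oxygen on C9. This is the retron of a carbonyl-ene ring closure of a prenyl group onto a 1,2-dicarbonyl unit.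

## Retrosynthetic reasoning

**20 ⇒ 14 (ester sequence).** The two esters are not made from a diol. Ketone 20 is traced through its dioxolane 19 to alcohol 17 and acid chloride 18; 17 comes from ketone 16 by hydride reduction; 16 comes from ketol 14 and acid 15. With an α-hydroxy ketone as the branch point, O8 is acylated while C9 is still a carbonyl, so the two oxygens are differentiated by oxidation state, and C9 is set last by reduction on the rigid bicycle.

**14 ⇒ 13 (key disconnection, bond C7–C8).** Cutting C7–C8 opens ring B to the monocyclic keto aldehyde 13, which carries a prenyl group on C5 and a glyoxal unit on C10. The forward reaction is an intramolecular carbonyl-ene reaction. It has to close ring B, create C7 and C8, generate the isopropenyl group from the prenyl group and leave C9 as the ketone needed above. This cut was chosen over C8–C9 or C9–C10 because it is the only one in which the isopropenyl group and both ring-B heteroatoms arise in the bond-forming event itself, so no oxidant ever has to discriminate against the 1,1-disubstituted alkene.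

**13 ⇒ 9 + 10 (C8–C9).** The glyoxal carbon C8 is added as the formyl-anion equivalent 10 to the ester carbon C9 of 9, through acyl dithiane 12. This keeps the 1,2-dicarbonyl masked until just before the key step.

**9 ⇒ 6 (functional-group level).** The ketal of 9 comes from the silyl enol ether of 8, and the C14 methyl of 8 from the formyl group of 6. The formyl group is needed in 6 because it is the activating and directing group of the cycloaddition; it is then reduced to the methyl it stands for.

**6 ⇒ 3 + 5 (bonds C4–C5 and C1–C10).** Ring A is cut to the 2-silyloxy diene 5 and the enal ester 3. The Diels–Alder reaction has to set C4, C5 and C10 together: the (E)-geometry of 3 places C14 trans to C9, the endo rule places C15 cis to C14, and a chiral Lewis acid sets the absolute sense. Ring A is made here and not by conjugate additions to a cyclohexenone because only the cycloaddition delivers the C10 substituent cis to the larger group on C5.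

**3 ⇒ 1 + 2 and 5 ⇒ 4.** The enal ester is the aldol condensation product of aldehyde 1 (which brings the prenyl group) and glyoxylate 2; diene 5 is the silyl dienol ether of enone 4.

## Alternatives that were turned down

**Alternative 1:** Textbook Robinson annulation of ring A onto ring B (bonds C4–C5 and C1–C10). Michael addition of the enolate of ring-B ketone A1 to 4, then aldol condensation, would give octalenone A2. It was turned down for four reasons:
- A1 is a 1,3-disposed (meta) menthane that the carvone-type chiral pool does not supply, so it needs its own asymmetric synthesis.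
- The Michael step must build the quaternary C5 next to C4 with facial control from the remote C7/C8 centres.
- A2 has C1=C10, and the cis fusion would need a conjugate reduction that spares the isopropenyl group; catalytic hydrogenation is excluded and dissolving metal favours the trans fusion.
- C9 is still unoxidised in A2 and would need a separate γ-oxidation.

**Alternative 2:** Anionic oxy-Cope rearrangement of a bicyclo[2.2.2]octenol (bond C4–C5 formed, bond C2–C7 given up). The masked o-benzoquinone A3 would be taken by cycloaddition with a ketene equivalent and addition of a (Z)-propenyl organometallic to carbinol A4, whose potassium alkoxide rearranges to the cis-decalin A5 with ring A complete. It was turned down because: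
- cycloadditions of dienes like A3 have no reliable catalytic enantioselective form, so a resolution would be needed;
- A4 requires telling two ketones apart;
- A5 has C6=C7–C8=O, so C7 is the α-carbon of an enone; the isopropenyl group cannot be introduced by conjugate addition, and a halogenation/cross-coupling/conjugate-reduction detour would end in a kinetic protonation from the convex face that gives the wrong C7 epimer.

The rings are won quickly but ring B would cost more steps than the whole present endgame.

**Alternative 3:** Desymmetrisation of a 4,4-disubstituted cyclohexadienone by an intramolecular Stetter reaction (bond C9–C10). Aldehyde A6, with C7 and C8 already in the side chain, would cyclise under a chiral N-heterocyclic carbene onto one of the two enone arms to give A7; a later conjugate methylation would set C4. It was turned down because: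
- the two arms differ only by methyl versus vinyl in the axial position of the forming ring, so the catalyst would have to override an unbiased substrate;
- an α-oxygenated aldehyde is prone to elimination at the acyl-anion stage;
- 4-allyl-type dienone precursors are prone to [3,3] shift and aromatisation;
- the C7/C8 stereocentres would have to be built beforehand on a chain attached to a neopentyl carbon, which costs more steps than the key step saves.

Key step: step 8

Assumption: 1, 2, 4, 10, 15 and 18 are taken as catalogue compounds; the eremophilane numbering defined above is used for every bicyclic compound.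

## Route

**Step 1**
Reactants: 1 5-methylhex-4-enal; 2 ethyl glyoxylate
Product: 3 ethyl (2E)-3-formyl-6-methylhepta-2,5-dienoate
Conditions: morpholine (20 mol%), AcOH (20 mol%), toluene, 4 Å MS, 60 °C
Reagents that add atoms: none
Why: Amine-catalysed crossed aldol condensation (the enamine of 1 adds to the non-enolisable aldehyde of 2, then dehydration); equilibration through the iminium ion should give the (E)-isomer with formyl trans to the ester, the geometry that later places C14 trans to C9.

**Step 2**
Reactants: 4 (3E)-pent-3-en-2-one
Product: 5 triisopropyl{[(3E)-penta-1,3-dien-2-yl]oxy}silane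
Conditions: i-Pr3SiOTf, Et3N, Et2O, 0 °C
Reagents that add atoms: triisopropylsilyl trifluoromethanesulfonate, CC(C)[Si](C(C)C)(C(C)C)OS(=O)(=O)C(F)(F)F
Why: Soft enolisation on the methyl side with O-silylation gives the cross-conjugated 2-silyloxy diene; the (E)-alkene is not touched.

**Step 3**
Reactants: 3 ethyl (2E)-3-formyl-6-methylhepta-2,5-dienoate; 5 triisopropyl{[(3E)-penta-1,3-dien-2-yl]oxy}silane
Product: 6 ethyl (1S,5S,6S)-6-formyl-5-methyl-6-(3-methylbut-2-en-1-yl)-3-[(triisopropylsilyl)oxy]cyclohex-3-ene-1-carboxylate
Conditions: oxazaborolidinium salt from (R)-3,3-diphenyl-1-(2-methylphenyl)tetrahydro-1H,3H-pyrrolo[1,2-c][1,3,2]oxazaborole and HNTf2 (20 mol%), 5 (1.5 equiv), CH2Cl2, −78 → −40 °C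
Reagents that add atoms: none
Why: Diels–Alder reaction under chiral oxazaborolidinium catalysis; the formyl-bound catalyst makes the ester-bearing carbon the electrophilic terminus, so the CH2 terminus of 5 bonds there and the methyl-bearing terminus bonds to the α-carbon (ring positions 1, 5 and 6 of 6 are the future C10, C4 and C5). Endo placement of the complexed formyl group puts the C4 methyl cis to CHO (future C14), and the (E)-dienophile keeps the ester (future C9) trans to CHO and cis to the prenyl group. The catalyst is expected to leave the Cα-si face of the bound enal open to the diene, which fixes the absolute configuration of all three centres at once.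

**Step 4**
Reactants: 6 ethyl (1S,5S,6S)-6-formyl-5-methyl-6-(3-methylbut-2-en-1-yl)-3-[(triisopropylsilyl)oxy]cyclohex-3-ene-1-carboxylate
Product: 8 ethyl (1S,5S,6R)-5,6-dimethyl-6-(3-methylbut-2-en-1-yl)-3-[(triisopropylsilyl)oxy]cyclohex-3-ene-1-carboxylate, via tosylhydrazone 7 (not isolated)
Conditions: TsNHNH2 (1.1 equiv), THF, 25 °C; then catecholborane (3 equiv), 0 °C; then NaOAc·3H2O, 65 °C
Reagents that add atoms: 4-methylbenzenesulfonohydrazide, Cc1ccc(S(=O)(=O)NN)cc1 (its atoms are in 7 only)
Why: Tosylhydrazone formation and Kabalka-type reduction (hydride addition to C=N, loss of sulfinate, loss of N2 from the diazene) turn the neopentyl formyl group into the C14 methyl. The aldehyde has no α-hydrogen, so no stereocentre is at risk; ester, silyl enol ether and prenyl group should be inert.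

**Step 5**
Reactants: 8 ethyl (1S,5S,6R)-5,6-dimethyl-6-(3-methylbut-2-en-1-yl)-3-[(triisopropylsilyl)oxy]cyclohex-3-ene-1-carboxylate
Product: 9 ethyl (7S,8R,9S)-8,9-dimethyl-8-(3-methylbut-2-en-1-yl)-1,4-dioxaspiro[4.5]decane-7-carboxylate
Conditions: ethane-1,2-diol (5 equiv), TsOH·H2O (5 mol%), CH2Cl2, 25 °C
Reagents that add atoms: ethane-1,2-diol, OCCO
Why: Acid-catalysed exchange of the silyl enol ether for the dioxolane (C-protonation, capture of the oxocarbenium ion by the diol). The enol ether must go before step 8 because it would out-compete the prenyl group as a nucleophile toward the glyoxal (bridging Mukaiyama aldol); the ketal also keeps C2 inert to the dithiane anion and to hydride.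

**Step 6**
Reactants: 9 ethyl (7S,8R,9S)-8,9-dimethyl-8-(3-methylbut-2-en-1-yl)-1,4-dioxaspiro[4.5]decane-7-carboxylate; 10 1,3-dithiane
Product: 12 (1,3-dithian-2-yl)[(7S,8R,9S)-8,9-dimethyl-8-(3-methylbut-2-en-1-yl)-1,4-dioxaspiro[4.5]decan-7-yl]methanone, via 2-lithio-1,3-dithiane 11 (not isolated)
Conditions: 10 (2.2 equiv), n-BuLi (2.2 equiv), THF, −30 °C; then 9, −78 → −20 °C; aq. NH4Cl
Reagents that add atoms: n-butyllithium, [Li]CCCC (lithium in 11 only)
Why: Corey–Seebach acylation of the dithiane anion by the ester; the acidic 2-acyl dithiane is deprotonated by the second equivalent, which stops over-addition. C8 of the target enters here at the aldehyde oxidation level.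

**Step 7**
Reactants: 12 (1,3-dithian-2-yl)[(7S,8R,9S)-8,9-dimethyl-8-(3-methylbut-2-en-1-yl)-1,4-dioxaspiro[4.5]decan-7-yl]methanone
Product: 13 2-[(7S,8R,9S)-8,9-dimethyl-8-(3-methylbut-2-en-1-yl)-1,4-dioxaspiro[4.5]decan-7-yl]-2-oxoacetaldehyde
Conditions: N-chlorosuccinimide, AgNO3, 2,6-lutidine, MeCN–H2O (4:1), 0 °C; azeotropic drying (toluene)
Reagents that add atoms: water, O
Why: Buffered oxidative hydrolysis of the dithioacetal (S-chlorination, silver-assisted hydrolysis) unmasks the α-keto aldehyde; dioxolanes and trisubstituted alkenes are routinely carried through these conditions. The product should be used crude after drying because it hydrates readily.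

**Step 8**
Reactants: 13 2-[(7S,8R,9S)-8,9-dimethyl-8-(3-methylbut-2-en-1-yl)-1,4-dioxaspiro[4.5]decan-7-yl]-2-oxoacetaldehyde
Product: 14 2,2-ethylenedioxy-8α-hydroxy-10βH-eremophil-11-en-9-one (4β,5β-dimethyl; 7β-isopropenyl; cis-fused)
Conditions: Me2AlCl (1.5 equiv), CH2Cl2 (0.01 M), −78 → −40 °C; aq. NaHCO3
Reagents that add atoms: none
Why: The Lewis acid binds the glyoxal; the aldehyde carbon C8 is attacked by the less substituted carbon (C7) of the prenyl double bond while an allylic methyl hydrogen passes to oxygen, a type 1 intramolecular carbonyl-ene reaction of the citronellal-to-isopulegol kind, with a glyoxylate-like activated enophile as the closest precedent. Ring B closes as a six-membered ring through a chair-like transition state (bond C7–C8, exo to the carbonyl), and the isopropenyl group is created in the same event. C7: chair A, in which the forming ring carries C1 and the C5 methyl equatorially and only C4 axially, should be preferred to chair B, which has the C5 methyl and C1 both axial on the forming ring and puts the C4 methyl 1,3-diaxial to a ketal oxygen on ring A; with the alkene equatorial in chair A the isopropenyl group comes out 7β, cis to C14. C8: the complexed carbonyl oxygen is equatorial in the same chair, so the hydroxyl is trans to the isopropenyl group (8α), and being α to the C9 ketone it can also settle into this equatorial position. The step needs chemoselectivity for the aldehyde over the neighbouring ketone (more electrophilic; six- instead of five-membered ring), regioselectivity for C7 over C11 (six- instead of seven-membered ring) and facial selectivity, which rests on the chair preference imposed by the cis substituents on C5 and C10. Me2AlCl also scavenges protons, which should suppress Prins-type chloride capture and migration of the new double bond.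

**Step 9**
Reactants: 14 2,2-ethylenedioxy-8α-hydroxy-10βH-eremophil-11-en-9-one; 15 (2R)-2-methylbutanoic acid
Product: 16 2,2-ethylenedioxy-8α-[(2R)-2-methylbutanoyloxy]-10βH-eremophil-11-en-9-one
Conditions: 15 (1.5 equiv), N-(3-dimethylaminopropyl)-N′-ethylcarbodiimide hydrochloride, 4-(dimethylamino)pyridine (cat.), CH2Cl2, 0 → 25 °C
Reagents that add atoms: none
Why: Steglich esterification of the only free hydroxyl; a simple α-branched alkyl acid is not expected to racemise under carbodiimide activation, so the (R) centre is carried in intact. Acylating O8 while C9 is still a ketone fixes which oxygen receives which acyl group.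

**Step 10**
Reactants: 16 2,2-ethylenedioxy-8α-[(2R)-2-methylbutanoyloxy]-10βH-eremophil-11-en-9-one
Product: 17 2,2-ethylenedioxy-8α-[(2R)-2-methylbutanoyloxy]-10βH-eremophil-11-en-9α-ol
Conditions: LiBH(s-Bu)3 (1.1 equiv), THF, −78 °C; AcOH, −78 °C
Reagents that add atoms: none
Why: The bulky borohydride should attack C9 along the equatorial trajectory from the convex β-face, because the axial α-approach is blocked by C4 (syn-axial to C9), giving the axial 9α-alcohol cis to the C8 ester. Low temperature and the cold acidic quench limit acyl migration; esters and ketal are not reduced at −78 °C.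

**Step 11**
Reactants: 17 2,2-ethylenedioxy-8α-[(2R)-2-methylbutanoyloxy]-10βH-eremophil-11-en-9α-ol; 18 (2E)-2-methylbut-2-enoyl chloride
Product: 19 2,2-ethylenedioxy-9α-[(2E)-2-methylbut-2-enoyloxy]-8α-[(2R)-2-methylbutanoyloxy]-10βH-eremophil-11-ene
Conditions: 18 (3 equiv), Et3N, 4-(dimethylamino)pyridine, CH2Cl2, 0 → 25 °C
Reagents that add atoms: none
Why: Acylation of the hindered axial alcohol by the acid chloride under nucleophilic catalysis; the (E)-acyl group is the stable geometry and should be retained.

**Step 12**
Reactants: 19 2,2-ethylenedioxy-9α-[(2E)-2-methylbut-2-enoyloxy]-8α-[(2R)-2-methylbutanoyloxy]-10βH-eremophil-11-ene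
Product: 20 (4S,5R,7R,8R,9S,10S)-9-[(2E)-2-methylbut-2-enoyloxy]-8-[(2R)-2-methylbutanoyloxy]eremophil-11-en-2-one (8α,9α-diacyloxy-10βH; CNP0312791.1)
Conditions: pyridinium p-toluenesulfonate (cat.), acetone–H2O (10:1), 50 °C
Reagents that add atoms: water, O
Why: Mild acid-catalysed hydrolysis of the dioxolane releases the C2 ketone; both esters and the isopropenyl group should survive, and C1 and C3 are methylene groups, so no stereocentre is exposed.

## Compound list

1 | 5-methylhex-4-enal | CC(C)=CCCC=O | starting material
2 | ethyl glyoxylate | CCOC(=O)C=O | starting material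
3 | ethyl (2E)-3-formyl-6-methylhepta-2,5-dienoate | CCOC(=O)/C=C(/C=O)CC=C(C)C | intermediate
4 | (3E)-pent-3-en-2-one | C/C=C/C(C)=O | starting material
5 | triisopropyl{[(3E)-penta-1,3-dien-2-yl]oxy}silane | C=C(O[Si](C(C)C)(C(C)C)C(C)C)/C=C/C | intermediate
6 | ethyl (1S,5S,6S)-6-formyl-5-methyl-6-(3-methylbut-2-en-1-yl)-3-[(triisopropylsilyl)oxy]cyclohex-3-ene-1-carboxylate | CCOC(=O)[C@H]1CC(O[Si](C(C)C)(C(C)C)C(C)C)=C[C@H](C)[C@@]1(C=O)CC=C(C)C | intermediate
7 | ethyl (1S,5S,6S)-5-methyl-6-(3-methylbut-2-en-1-yl)-6-{(E)-[2-(4-methylbenzenesulfonyl)hydrazinylidene]methyl}-3-[(triisopropylsilyl)oxy]cyclohex-3-ene-1-carboxylate | CCOC(=O)[C@H]1CC(O[Si](C(C)C)(C(C)C)C(C)C)=C[C@H](C)[C@@]1(/C=N/NS(=O)(=O)c2ccc(C)cc2)CC=C(C)C | intermediate (not isolated)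
8 | ethyl (1S,5S,6R)-5,6-dimethyl-6-(3-methylbut-2-en-1-yl)-3-[(triisopropylsilyl)oxy]cyclohex-3-ene-1-carboxylate | CCOC(=O)[C@H]1CC(O[Si](C(C)C)(C(C)C)C(C)C)=C[C@H](C)[C@@]1(C)CC=C(C)C | intermediate
9 | ethyl (7S,8R,9S)-8,9-dimethyl-8-(3-methylbut-2-en-1-yl)-1,4-dioxaspiro[4.5]decane-7-carboxylate | CCOC(=O)[C@H]1CC2(OCCO2)C[C@H](C)[C@@]1(C)CC=C(C)C | intermediate
10 | 1,3-dithiane | C1CSCSC1 | starting material
11 | 2-lithio-1,3-dithiane | [Li]C1SCCCS1 | intermediate (not isolated)
12 | (1,3-dithian-2-yl)[(7S,8R,9S)-8,9-dimethyl-8-(3-methylbut-2-en-1-yl)-1,4-dioxaspiro[4.5]decan-7-yl]methanone | O=C(C1SCCCS1)[C@H]1CC2(OCCO2)C[C@H](C)[C@@]1(C)CC=C(C)C | intermediate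
13 | 2-[(7S,8R,9S)-8,9-dimethyl-8-(3-methylbut-2-en-1-yl)-1,4-dioxaspiro[4.5]decan-7-yl]-2-oxoacetaldehyde | O=CC(=O)[C@H]1CC2(OCCO2)C[C@H](C)[C@@]1(C)CC=C(C)C | intermediate
14 | 2,2-ethylenedioxy-8α-hydroxy-10βH-eremophil-11-en-9-one | C=C(C)[C@H]1C[C@@]2(C)[C@H](CC3(OCCO3)C[C@@H]2C)C(=O)[C@@H]1O | intermediate
15 | (2R)-2-methylbutanoic acid | CC[C@@H](C)C(=O)O | starting material
16 | 2,2-ethylenedioxy-8α-[(2R)-2-methylbutanoyloxy]-10βH-eremophil-11-en-9-one | C=C(C)[C@H]1C[C@@]2(C)[C@H](CC3(OCCO3)C[C@@H]2C)C(=O)[C@@H]1OC(=O)[C@H](C)CC | intermediate
17 | 2,2-ethylenedioxy-8α-[(2R)-2-methylbutanoyloxy]-10βH-eremophil-11-en-9α-ol | C=C(C)[C@H]1C[C@@]2(C)[C@H](CC3(OCCO3)C[C@@H]2C)[C@H](O)[C@@H]1OC(=O)[C@H](C)CC | intermediate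
18 | (2E)-2-methylbut-2-enoyl chloride (tigloyl chloride) | ClC(=O)/C(C)=C/C | starting material
19 | 2,2-ethylenedioxy-9α-[(2E)-2-methylbut-2-enoyloxy]-8α-[(2R)-2-methylbutanoyloxy]-10βH-eremophil-11-ene | C=C(C)[C@H]1C[C@@]2(C)[C@H](CC3(OCCO3)C[C@@H]2C)[C@H](OC(=O)/C(C)=C/C)[C@@H]1OC(=O)[C@H](C)CC | intermediate
20 | (4S,5R,7R,8R,9S,10S)-9-[(2E)-2-methylbut-2-enoyloxy]-8-[(2R)-2-methylbutanoyloxy]eremophil-11-en-2-one | C=C(C)[C@H]1C[C@@]2(C)[C@H](CC(=O)C[C@@H]2C)[C@H](OC(=O)/C(C)=C/C)[C@@H]1OC(=O)[C@H](C)CC | target

## Step count and least certain steps

Total: 12 steps. Longest linear sequence: 11 steps (steps 1 and 3–12; step 2 is a one-step side branch).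

**Step 8 (key step).** Most likely to go wrong: loss of facial selectivity, i.e. partial closure through chair B, which gives the diastereomer epimeric at both C7 and C8 relative to C5/C10. The two chairs differ by little more than one 1,3-diaxial interaction. The leak would grow if the strong Lewis acid ionises the dioxolane (an oxocarbenium ion at C2 flattens ring A) or diverts the reaction onto a stepwise Prins path. Fallback, from 13 and back at 14: the same bond is made through a closed, metal-templated transition state under neutral aqueous conditions. Ene-type allylic chlorination of the prenyl group (N-chlorosuccinimide, PhSeCl cat., CH2Cl2) would give the secondary allylic chloride F1. Indium metal in THF–H2O then generates the allylindium species, which adds through its γ-carbon (C7) to the hydrated aldehyde in an intramolecular Barbier-type allylation and returns 14. This path has no cationic character, leaves the ketal alone and gives the trans C7/C8 relationship from its compact cyclic array.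

**Step 3.** Most likely to go wrong: insufficient enantioselectivity, with some endo/exo leakage. The enal is both α-branched and β-acylated, so binding of the catalyst at the ester, or a loosely organised formyl complex, can compete with the complex that the facial model requires; open-chain Mukaiyama–Michael addition of 5 would be a second drain. The sense of induction is assigned by analogy with 2-substituted acroleins and would have to be confirmed. Fallback, from 3 and 5 and back at 6: the cycloaddition is promoted by the achiral Lewis acid EtAlCl2 (formyl-bound aluminium keeps the regio- and endo-control), which gives racemic 6; the racemate is resolved by preparative chromatography on a chiral stationary phase, and the mirror-image adduct F2 is discarded.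

**Step 6.** Most likely to go wrong: enolisation instead of addition. The ester sits on a tertiary carbon next to the quaternary C5, so the bulky sulfur-stabilised anion may deprotonate C10–H faster than it adds, returning ester that is partly epimerised at C10. Fallback, from 9 and back at 12: the ester is reduced with i-Bu2AlH at −78 °C to aldehyde F3, the lithiated dithiane 11 is added to this far more electrophilic carbonyl to give carbinol F4 (both epimers), and oxidation with Dess–Martin periodinane gives 12.

**Step 10.** Most likely to go wrong: 1,2-acyl migration of the 2-methylbutanoyl group from O8 to the newly formed cis-alkoxide on O9 before the quench (the two oxygens are gauche), which would scramble the positions of the two esters; partial reduction of the ester is a lesser concern. Fallback, from 14 and back at 17: the order is reversed. The free ketol 14 is reduced with the same hydride to the cis-diol F5, where no ester is present to migrate; then only the unhindered equatorial 8α-hydroxyl is acylated with 15 (carbodiimide, −20 °C), relying on the steric difference from the axial, C4-flanked 9α-hydroxyl.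

**Step 11.** Most likely to go wrong: slow acylation of the axial 9α-hydroxyl by the conjugated, α-branched acyl chloride, so that the basic conditions have time to promote 8→9 acyl migration. Fallback, from 17 and back at 19: the alcohol is acylated with the more electrophilic, saturated 2-(diethoxyphosphoryl)propanoic acid (dicyclohexylcarbodiimide, 4-(dimethylamino)pyridine) to give the phosphonate ester F6, and the tiglate is built in place by Horner–Wadsworth–Emmons olefination with acetaldehyde (LiCl, DBU, MeCN), which is (E)-selective for this α-methyl phosphonate.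

## Further compounds

F1 | step 8 | 2-[(7S,8R,9S)-8-(2-chloro-3-methylbut-3-en-1-yl)-8,9-dimethyl-1,4-dioxaspiro[4.5]decan-7-yl]-2-oxoacetaldehyde (both epimers at the chlorinated carbon) | O=CC(=O)[C@H]1CC2(OCCO2)C[C@H](C)[C@@]1(C)CC(Cl)C(C)=C
F2 | step 3 | ethyl (1R,5R,6R)-6-formyl-5-methyl-6-(3-methylbut-2-en-1-yl)-3-[(triisopropylsilyl)oxy]cyclohex-3-ene-1-carboxylate (enantiomer of 6) | CCOC(=O)[C@@H]1CC(O[Si](C(C)C)(C(C)C)C(C)C)=C[C@@H](C)[C@]1(C=O)CC=C(C)C
F3 | step 6 | (7S,8R,9S)-8,9-dimethyl-8-(3-methylbut-2-en-1-yl)-1,4-dioxaspiro[4.5]decane-7-carbaldehyde | O=C[C@H]1CC2(OCCO2)C[C@H](C)[C@@]1(C)CC=C(C)C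
F4 | step 6 | (1,3-dithian-2-yl)[(7S,8R,9S)-8,9-dimethyl-8-(3-methylbut-2-en-1-yl)-1,4-dioxaspiro[4.5]decan-7-yl]methanol (both carbinol epimers) | OC(C1SCCCS1)[C@H]1CC2(OCCO2)C[C@H](C)[C@@]1(C)CC=C(C)C
F5 | step 10 | 2,2-ethylenedioxy-10βH-eremophil-11-ene-8α,9α-diol | C=C(C)[C@H]1C[C@@]2(C)[C@H](CC3(OCCO3)C[C@@H]2C)[C@H](O)[C@@H]1O
F6 | step 11 | 9α-[2-(diethoxyphosphoryl)propanoyloxy]-2,2-ethylenedioxy-8α-[(2R)-2-methylbutanoyloxy]-10βH-eremophil-11-ene (both epimers at the phosphonate-bearing carbon) | C=C(C)[C@H]1C[C@@]2(C)[C@H](CC3(OCCO3)C[C@@H]2C)[C@H](OC(=O)C(C)P(=O)(OCC)OCC)[C@@H]1OC(=O)[C@H](C)CC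
A1 | alternative 1 | (4R,5S)-5-[(tert-butyldimethylsilyl)oxy]-2-methyl-4-(prop-1-en-2-yl)cyclohexan-1-one (C2 epimers) | CC1C[C@H](C(C)=C)[C@@H](O[Si](C)(C)C(C)(C)C)CC1=O
A2 | alternative 1 | 8α-[(tert-butyldimethylsilyl)oxy]eremophila-1(10),11-dien-2-one | C=C(C)[C@H]1C[C@@]2(C)C(=CC(=O)C[C@@H]2C)C[C@@H]1O[Si](C)(C)C(C)(C)C
A3 | alternative 2 | 6,6-dimethoxy-4-methylcyclohexa-2,4-dien-1-one | O=C1C=CC(C)=CC1(OC)OC
A4 | alternative 2 | 6-hydroxy-3,3-dimethoxy-8-methyl-6-[(1Z)-prop-1-en-1-yl]bicyclo[2.2.2]oct-7-en-2-one (racemic; one enantiomer drawn, propenyl syn to the ring alkene) | C/C=C\[C@@]1(O)C[C@H]2C(C)=C[C@@H]1C(=O)C2(OC)OC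
A5 | alternative 2 | 9,9-dimethoxy-4β,5β-dimethyl-10βH-decal-6-ene-2,8-dione (eremophilane numbering; racemic, one enantiomer drawn) | O=C1C=C[C@@]2(C)[C@H](CC(=O)C[C@@H]2C)C1(OC)OC
A6 | alternative 3 | 2-[(tert-butyldimethylsilyl)oxy]-4-(1-methyl-4-oxocyclohexa-2,5-dien-1-yl)-3-(prop-1-en-2-yl)butanal (C2 and C3 configured as C8 and C7 of 20) | C=C(C)[C@@H](CC1(C)C=CC(=O)C=C1)[C@@H](O[Si](C)(C)C(C)(C)C)C=O
A7 | alternative 3 | 8α-[(tert-butyldimethylsilyl)oxy]-15-nor-10βH-eremophila-3,11-diene-2,9-dione | C=C(C)[C@H]1C[C@@]2(C)[C@H](CC(=O)C=C2)C(=O)[C@@H]1O[Si](C)(C)C(C)(C)C
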